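**Retrosynthetic overview**

1. The target is cut at the C15 ester to (13S)-labdane-8α,15-diol (21) and 3-phenylpropanoyl chloride. The 8α-OH and C17 come from the 8(17)-alkene 19 (epoxidation, hydride), and 19 comes from the 8-ketone 18.
2. Ring A is closed last, at C3–C4: in the nopinone 15, C4 is still tied to C7 in a cyclobutane. SnCl4 at the C8 ketone breaks C4–C7, and the freed gem-dimethyl cation C4 is captured by the allyl group on C10 to give the trans-decalin 17.
3. Enabling feature: ring B (C5–C10) carries C4(Me)2 on C5 and oxygen on C8, and C4 lies 1,3 to C7. Drawing the bond C4–C7 gives the four-membered ring C4–C5–C6–C7 of a pinane, so the ten carbons of (+)-verbenone are C4–C10, C18, C19 and C20, and its C5 stereocentre is C5 of the target.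
4. C10 is set by conjugate allylation of verbenone anti to the bridge. C9 is set by aldol condensation with aldehyde 6, then conjugate reduction with protonation anti to the bridge.
5. C11–C15 with C13 come from methyl hydrogen (R)-3-methylglutarate (ester arm becomes C11/C12, acid arm becomes C14/C15). Ring order: cyclobutane and ring B from the chiral pool, ring A last.

Key step: step 7

Remark: labdane numbering is used for every atom (pinane C2/C3/C4/C5/C6/C7/C1 = labdane C8/C9/C10/C5/C4/C6/C7), and (1R,5R)-(+)-verbenone and methyl hydrogen (R)-3-methylglutarate are taken as purchasable.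

**Step 1**
Reactants: 1 methyl hydrogen (R)-3-methylglutarate
Product: 3 (S)-4-methyltetrahydro-2H-pyran-2-one, via lithium (S)-5-hydroxy-3-methylpentanoate 2 (not isolated)
Conditions: LiBH4, THF, 0 °C to rt; then 2 M HCl, rt
Reagents that add atoms: none
Why: Chemoselective borohydride reduction, in which LiBH4 reduces the methyl ester but not the lithium carboxylate and the 5-hydroxy acid lactonises on acidification; the stereocentre is not involved (the descriptor changes only through a priority switch).

**Step 2**
Reactants: 3 (S)-4-methyltetrahydro-2H-pyran-2-one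
Product: 5 methyl (R)-5-iodo-3-methylpentanoate, via trimethylsilyl (R)-5-iodo-3-methylpentanoate 4 (not isolated)
Conditions: TMSI, CH2Cl2, rt; then MeOH, rt
Reagents that add atoms: iodotrimethylsilane C[Si](C)(C)I; methanol CO
Why: Silyl iodide cleavage of a lactone (iodide attacks the O–CH2 carbon of the silyl-activated lactone by SN2), followed by acid-catalysed methanolysis and esterification of the silyl ester; the stereocentre is remote from both reacting carbons.

**Step 3**
Reactants: 5 methyl (R)-5-iodo-3-methylpentanoate
Product: 6 methyl (S)-3-methyl-5-oxopentanoate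
Conditions: N-methylmorpholine N-oxide, DMSO, rt
Reagents that add atoms: N-methylmorpholine N-oxide C[N+]1([O-])CCOCC1
Why: Ganem (Kornblum-type) oxidation, in which the N-oxide oxygen displaces the primary iodide and the alkoxyammonium salt collapses to the aldehyde; no stereocentre is touched (the descriptor becomes S by priority change).

**Step 4**
Reactants: 7 (1R,5R)-(+)-verbenone
Product: 9 (1R,4R,5R)-4-allyl-4,6,6-trimethylbicyclo[3.1.1]heptan-2-one (allyl anti to the gem-dimethyl bridge), via trimethylsilyl enol ether 8 (not isolated)
Conditions: allylMgBr, CuBr·SMe2, TMSCl, THF, −78 °C; then 1 M HCl, THF, 0 °C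
Reagents that add atoms: allylmagnesium bromide C=CC[Mg]Br
Why: TMSCl-accelerated organocopper conjugate addition delivers the allyl group to the β-carbon C10 from the face opposite the gem-dimethyl bridge, so that the C20 methyl ends syn to C4 and the new quaternary centre C10 has the target configuration; mild acid then hydrolyses the silyl enol ether.

**Step 5**
Reactants: 9 (1R,4R,5R)-4-allyl-4,6,6-trimethylbicyclo[3.1.1]heptan-2-one; 6 methyl (S)-3-methyl-5-oxopentanoate
Product: 13 methyl (3S)-5-[4-allyl-4,6,6-trimethyl-2-oxobicyclo[3.1.1]heptan-3-ylidene]-3-methylpentanoate (ring configuration as in 9, Z drawn), via lithium enolate 10 (not isolated), via lithium aldolate 11 (not isolated), via mesylate 12 (not isolated)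
Conditions: LDA, THF, −78 °C; 6, −78 °C; MsCl, −78 to 0 °C; DBU, 0 to 40 °C
Reagents that add atoms: none
Why: Aldol condensation in three telescoped events (directed aldol addition of the only possible enolate, C7 being a bridgehead; O-mesylation; E1cB elimination), in which the centres created at C9 and C11 are erased again and the alkene geometry is irrelevant for step 6.

**Step 6**
Reactants: 13 the alkylidene ketone
Product: 15 methyl (3S)-5-[4-allyl-4,6,6-trimethyl-2-oxobicyclo[3.1.1]heptan-3-yl]-3-methylpentanoate (ring configuration as in 9, C3 side chain cis to the gem-dimethyl bridge and cis to the C4 methyl), via lithium enolate 14 (not isolated)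
Conditions: L-Selectride, THF, −78 °C; then AcOH, −78 °C
Reagents that add atoms: none
Why: Conjugate (1,4-) reduction with a hindered trialkylborohydride gives the lithium enolate, which should be protonated kinetically at C9 from the face opposite the gem-dimethyl bridge (the approach control that turns alkylidene pinanones into the cis ketones), so that H-9 ends anti to the bridge and the side chain syn to it, which is 9α-H of the target.

**Step 7**
Reactants: 15 the 3,4,4-trisubstituted nopinone
Product: 17 methyl (13S)-2α-chloro-8-oxo-17-norlabdan-15-oate, via ring-opened stannyl enolate cation 16 (not isolated)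
Conditions: SnCl4, CH2Cl2, −78 to 0 °C; aq. NaHCO3
Reagents that add atoms: tin(IV) chloride Cl[Sn](Cl)(Cl)Cl
Why: Proposed new method: SnCl4 bound to the C8 ketone should trigger heterolysis of the strained cyclobutane bond C7–C4 (the one bond that is both α to the carbonyl and able to leave a tertiary cation), giving a stannyl enolate at C7=C8 and the 2-propyl cation C4 on C5 with release of the four-ring strain. The freed ring-B half-chair can place the cation arm on C5 and the allyl group on C10 trans-diequatorial, and the terminal alkene carbon C3 then attacks C4 through a chair transition state in 6-endo-trig (Markovnikov) mode, which closes ring A, forms the quaternary gem-dimethyl carbon and leaves a C2 cation that collapses with chloride from the stannate by anti addition (equatorial 2α-Cl, a centre deleted in step 8). The closest known reaction type is the Lewis acid-induced cyclobutane cleavage of 4-aryl-6,6-dimethylnorpinan-2-ones, in which the same gem-dimethyl cation is captured by a phenolic oxygen to close a trans-fused 2,2-dimethylchroman, together with acylcyclopropane–olefin and Prins-type cation–olefin cyclisations; here a carbon π-nucleophile takes the place of oxygen. No ring-fusion stereocentre is made in the step: C5 keeps the verbenone configuration because its bond to C4 is never broken, C10 was fixed in step 4, and their trans relation (allyl anti to the bridge) is what becomes the trans-decalin. The step needs cyclisation to outrun proton loss from the C4 cation and 5-exo closure; the 1,6-relation of cation and alkene terminus, the Markovnikov bias and the reversibility of chloride capture at C4 should secure this.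

**Step 8**
Reactants: 17 methyl (13S)-2α-chloro-8-oxo-17-norlabdan-15-oate
Product: 18 methyl (13S)-8-oxo-17-norlabdan-15-oate
Conditions: Bu3SnH, AIBN (cat.), PhMe, 110 °C
Reagents that add atoms: none
Why: Radical chain dehalogenation with tributyltin hydride removes the C2 chloride under neutral conditions that neither enolise C9 nor touch the ketone and the ester.

**Step 9**
Reactants: 18 methyl (13S)-8-oxo-17-norlabdan-15-oate
Product: 19 methyl (13S)-labd-8(17)-en-15-oate
Conditions: Zn, CH2Br2, TiCl4, THF/CH2Cl2, 0 °C to rt
Reagents that add atoms: dibromomethane BrCBr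
Why: Takai–Lombardo methylenation, whose gem-dimetallic zinc/titanium reagent is non-basic, converts hindered enolisable ketones to methylene compounds without epimerising C9 and leaves the ester alone.

**Step 10**
Reactants: 19 methyl (13S)-labd-8(17)-en-15-oate
Product: 20 methyl (13S)-8α,17-epoxylabdan-15-oate
Conditions: mCPBA, NaHCO3, CH2Cl2, 0 °C
Reagents that add atoms: mCPBA OOC(=O)c1cccc(Cl)c1
Why: Prilezhaev epoxidation of the only alkene, in which the peracid should approach the exocyclic C8=C17 bond from the α face, away from the axial C10 methyl that is 1,3-syn to the β face of C8, which sets C8 with oxygen α.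

**Step 11**
Reactants: 20 methyl (13S)-8α,17-epoxylabdan-15-oate
Product: 21 (13S)-labdane-8α,15-diol
Conditions: LiAlH4, THF, 0 °C to reflux; aq. NaOH work-up
Reagents that add atoms: none
Why: Hydride reduction, in which SN2 opening of the spiro-epoxide at the primary carbon C17 leaves the tertiary 8α-alcohol with C17 as the axial methyl (C8 configuration unchanged) and the same reagent reduces the methyl ester to the C15 alcohol.

**Step 12**
Reactants: 21 (13S)-labdane-8α,15-diol; 22 3-phenylpropanoyl chloride
Product: 23 (13S)-8α-hydroxylabdan-15-yl 3-phenylpropanoate, the target (5S,8R,9R,10S,13S)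
Conditions: pyridine, CH2Cl2, 0 °C
Reagents that add atoms: none
Why: Acylation with an acid chloride (esterification) is selective for the primary C15 hydroxyl, the hindered tertiary 8-hydroxyl being inert under these conditions.

**Compound list**

1 | methyl hydrogen (R)-3-methylglutarate | C[C@@H](CC(=O)OC)CC(O)=O | starting material
2 | (S)-5-hydroxy-3-methylpentanoic acid (lithium salt in the flask) | C[C@@H](CCO)CC(O)=O | intermediate
3 | (S)-4-methyltetrahydro-2H-pyran-2-one | C[C@H]1CCOC(=O)C1 | intermediate
4 | trimethylsilyl (R)-5-iodo-3-methylpentanoate | C[C@@H](CCI)CC(=O)O[Si](C)(C)C | intermediate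
5 | methyl (R)-5-iodo-3-methylpentanoate | C[C@@H](CCI)CC(=O)OC | intermediate
6 | methyl (S)-3-methyl-5-oxopentanoate | C[C@@H](CC=O)CC(=O)OC | intermediate
7 | (1R,5R)-(+)-verbenone | CC1=CC(=O)[C@@H]2C[C@H]1C2(C)C | starting material
8 | trimethylsilyl enol ether of 9 | C=CC[C@]1(C)C=C(O[Si](C)(C)C)[C@@H]2C[C@H]1C2(C)C | intermediate
9 | (1R,4R,5R)-4-allyl-4,6,6-trimethylbicyclo[3.1.1]heptan-2-one | C=CC[C@]1(C)CC(=O)[C@@H]2C[C@H]1C2(C)C | intermediate
10 | lithium enolate of 9 | C=CC[C@]1(C)C=C(O[Li])[C@@H]2C[C@H]1C2(C)C | intermediate
11 | lithium aldolate of 9 and 6 (aldehyde added anti to the bridge, carbinol epimers) | C=CC[C@]1(C)[C@H](C(O[Li])C[C@H](C)CC(=O)OC)C(=O)[C@@H]2C[C@H]1C2(C)C | intermediate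
12 | methanesulfonate of the aldol adduct | C=CC[C@]1(C)[C@H](C(OS(C)(=O)=O)C[C@H](C)CC(=O)OC)C(=O)[C@@H]2C[C@H]1C2(C)C | intermediate
13 | methyl (3S)-5-[4-allyl-4,6,6-trimethyl-2-oxobicyclo[3.1.1]heptan-3-ylidene]-3-methylpentanoate (Z) | C=CC[C@]1(C)C(=C/C[C@H](C)CC(=O)OC)/C(=O)[C@@H]2C[C@H]1C2(C)C | intermediate
14 | lithium enolate from 1,4-reduction of 13 | C=CC[C@]1(C)C(CC[C@H](C)CC(=O)OC)=C(O[Li])[C@@H]2C[C@H]1C2(C)C | intermediate
15 | methyl (3S)-5-[4-allyl-4,6,6-trimethyl-2-oxobicyclo[3.1.1]heptan-3-yl]-3-methylpentanoate, side chain cis to the gem-dimethyl bridge | C=CC[C@]1(C)[C@@H](CC[C@H](C)CC(=O)OC)C(=O)[C@@H]2C[C@H]1C2(C)C | intermediate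
16 | ring-opened tetrachlorostannyl enolate with the C4 tertiary cation | C=CC[C@]1(C)[C@@H](CC[C@H](C)CC(=O)OC)C(O[Sn-](Cl)(Cl)(Cl)Cl)=CC[C@H]1[C+](C)C | intermediate
17 | methyl (13S)-2α-chloro-8-oxo-17-norlabdan-15-oate | COC(=O)C[C@@H](C)CC[C@H]1C(=O)CC[C@H]2C(C)(C)C[C@H](Cl)C[C@]12C | intermediate
18 | methyl (13S)-8-oxo-17-norlabdan-15-oate | COC(=O)C[C@@H](C)CC[C@H]1C(=O)CC[C@H]2C(C)(C)CCC[C@]12C | intermediate
19 | methyl (13S)-labd-8(17)-en-15-oate | COC(=O)C[C@@H](C)CC[C@H]1C(=C)CC[C@H]2C(C)(C)CCC[C@]12C | intermediate
20 | methyl (13S)-8α,17-epoxylabdan-15-oate | COC(=O)C[C@@H](C)CC[C@H]1[C@@]3(CO3)CC[C@H]2C(C)(C)CCC[C@]12C | intermediate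
21 | (13S)-labdane-8α,15-diol | C[C@H](CCO)CC[C@@H]1[C@@]2(C)CCCC(C)(C)[C@@H]2CC[C@@]1(C)O | intermediate
22 | 3-phenylpropanoyl chloride | O=C(Cl)CCc1ccccc1 | starting material
23 | (13S)-8α-hydroxylabdan-15-yl 3-phenylpropanoate | C[C@H](CCOC(=O)CCc1ccccc1)CC[C@@H]1[C@@]2(C)CCCC(C)(C)[C@@H]2CC[C@@]1(C)O | target

**Step count and risks**

Total step count: 12. Longest linear sequence: 11 steps (steps 1–3 and 5–12, from 1); the verbenone branch (steps 4–12) has 9.

Steps most likely to fail:

Step 7 (new method). The C4 cation may lose a proton toward C5 or C18 faster than the alkene captures it, and re-protonation would then scramble the ring-fusion configuration. The secondary C2 cation may also undergo hydride or methyl shifts, or chloride capture at C4 may stall the cascade. The fallback separates the two events with known chemistry and sets out from 15. Anhydrous HCl in acetic acid at 0 °C should open the cyclobutane, as known for nopinone-type cyclobutyl ketones, to the isolable tertiary chloride methyl (13S)-4-chloro-8-oxo-17-nor-3,4-secolabd-2-en-15-oate F1. This chloride is then ionised under mild Lewis acid catalysis (ZnCl2·OEt2, CH2Cl2, −78 °C), conditions under which tert-alkyl chlorides add across alkenes with transfer of chloride, so that ring A closes at low temperature next to a tight chloride counter-ion. The fallback returns to the route at 17.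

Step 4. The allyl metal may transfer to the carbonyl carbon (1,2-addition) instead of the hindered, fully substituted β-carbon C10. The fallback makes use of exactly this and sets out from 7. Allylmagnesium bromide alone (THF, −78 °C) should add 1,2 from the face opposite the bridge to give the tertiary bis-allylic alcohol (1R,5R)-2-allyl-4,6,6-trimethylbicyclo[3.1.1]hept-3-en-2-ol F2. Potassium hydride and 18-crown-6 in THF should then bring about the anionic oxy-Cope rearrangement, which moves the allyl group suprafacially from C8 to C10 on the same anti-bridge face and leaves the enolate. Protonation returns to the route at 9.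

Step 6. Facial selectivity in the protonation of enolate 14 may be poor, or the crowded cis ketone may epimerise at C9 on handling or under the Lewis acid of step 7. The fallback postpones the C9 decision until ring A is closed and sets out from 13. The alkylidene ketone is taken as such through the step 7 conditions (the C8 carbonyl remains the electron sink and the fragmentation product is a cross-conjugated stannyl dienolate) to give methyl (13S)-2α-chloro-8-oxo-17-norlabd-9(11)-en-15-oate F3. Hydrogenation (H2, Pd/C, EtOAc) should then deliver hydrogen to C9 from the α face, opposite the axial C10 methyl, in a ring system where the 9α-H epimer should also be the more stable one. The fallback returns to the route at 17.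

**Further compounds**

F1 | step 7 | methyl (13S)-4-chloro-8-oxo-17-nor-3,4-secolabd-2-en-15-oate | C=CC[C@]1(C)[C@@H](CC[C@H](C)CC(=O)OC)C(=O)CC[C@H]1C(C)(C)Cl
F2 | step 4 | (1R,5R)-2-allyl-4,6,6-trimethylbicyclo[3.1.1]hept-3-en-2-ol (allyl anti to the gem-dimethyl bridge) | C=CC[C@@]1(O)C=C(C)[C@H]2C[C@@H]1C2(C)C
F3 | step 6 | methyl (13S)-2α-chloro-8-oxo-17-norlabd-9(11)-en-15-oate (Z) | COC(=O)C[C@@H](C)C/C=C1\C(=O)CC[C@H]2C(C)(C)C[C@H](Cl)C[C@]12C
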